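**Retrosynthetic overview**

1. Target 27 is a 2,3-trans-3,4-trans guibourtinidol unit (rings A, C, B) joined C4→C6′ to the catechol ring E of a 2,3-trans fisetinidol unit (benzo ring D, pyran ring F); the last step is hydrogenolysis of hexabenzyl ether 26.
2. Key disconnection: the aryl ether bond O1–C8a of the lower pyran ring F. 26 comes from open-chain phenol 22 by dearomatisation of ring D, 6-exo oxa-Michael addition of the C2 hydroxyl and dehydrative rearomatisation, telescoped in one operation.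
3. Enabling feature: ring D carries its only oxygen at C7, para to C4a and meta to C8a. Ring D + C4 + C3(OH) + C2 is therefore the skeleton of L-tyrosine (Cα = C3, S), and the dearomatised para-alkylphenol exposes C8a as an enone β-carbon six atoms from the C2 oxygen.
4. 22 comes from ketone 20 (chelation-controlled reduction sets lower C2), made from aryllithium 19 (from bromide 12) and the tyrosine-derived Weinreb amide 18.
5. 12 comes from (S)-flavanone 4 (asymmetric conjugate addition to chromone 2) by Grignard addition, dehydration and hydroboration (sets upper C3 and C4). Ring order: ring C is carried from the chromone; ring F is closed last, in the key step.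

Key step: step 15

Remark (assumption): the ligand antipode in step 2 is chosen by analogy with the facial sense known for cyclic enones with this catalyst; if the addition runs with the opposite sense, (S)-t-BuPyOx is used and nothing else changes.

Atom numbers are flavan numbers within each unit ("upper" = the 4-substituted unit).

**Route**

Step 1
Reactants: 1 7-hydroxy-4H-chromen-4-one
Product: 2 7-(benzyloxy)-4H-chromen-4-one
Conditions: BnBr, K2CO3, DMF, 60 °C
Reagents that add atoms: benzyl bromide, BrCc1ccccc1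
Why: Williamson etherification of the only acidic OH under carbonate conditions that leave the base-sensitive pyranone ring intact.

Step 2
Reactants: 2 7-(benzyloxy)-4H-chromen-4-one; 3 [4-(benzyloxy)phenyl]boronic acid
Product: 4 (2S)-7-(benzyloxy)-2-[4-(benzyloxy)phenyl]chroman-4-one
Conditions: Pd(OCOCF3)2 (5 mol%), (R)-t-BuPyOx (6 mol%), NH4PF6 (30 mol%), H2O (5 equiv), ClCH2CH2Cl, 60 °C
Reagents that add atoms: none
Why: Pd-catalysed asymmetric conjugate addition of an arylboronic acid to a chromone with a pyridine–oxazoline ligand forms the C2–aryl bond, the ligand shielding one enone face so that the (2S)-flavanone should result.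

Step 3
Reactants: 5 4,5-dibromobenzene-1,2-diol
Product: 6 1,2-bis(benzyloxy)-4,5-dibromobenzene
Conditions: BnBr, K2CO3, DMF, 60 °C
Reagents that add atoms: benzyl bromide, BrCc1ccccc1
Why: double Williamson etherification of the catechol.

Step 4
Reactants: 6 1,2-bis(benzyloxy)-4,5-dibromobenzene; 4 (2S)-7-(benzyloxy)-2-[4-(benzyloxy)phenyl]chroman-4-one
Product: 9 (2S)-7-(benzyloxy)-2-[4-(benzyloxy)phenyl]-4-[4,5-bis(benzyloxy)-2-bromophenyl]-2H-chromene, via arylmagnesium chloride 7 (not isolated), via tertiary carbinol 8 (not isolated)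
Conditions: 6, i-PrMgCl·LiCl, THF, −15 °C; then 4, LaCl3·2LiCl, THF, −15 → 0 °C; aq NH4Cl; crude carbinol, PPTS (10 mol%), 4 Å MS, CH2Cl2, rt
Reagents that add atoms: none
Why: Br/Mg exchange on one of the two equivalent C–Br bonds gives an ortho-bromo Grignard reagent that is stable below 0 °C, LaCl3·2LiCl-promoted 1,2-addition to the enolisable ketone should outrun enolisation so that C2 is kept, and acid-catalysed E1 dehydration of the doubly benzylic carbinol can only lose a proton from C3.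

Step 5
Reactants: 9 (2S)-4-aryl-2H-chromene
Product: 11 (2R,3S,4S)-7-(benzyloxy)-2-[4-(benzyloxy)phenyl]-4-[4,5-bis(benzyloxy)-2-bromophenyl]chroman-3-ol, via alkylborane 10 (not isolated)
Conditions: BH3·THF, THF, 0 °C → rt; then NaOH, H2O2, H2O, 0 °C → rt
Reagents that add atoms: hydrogen peroxide, OO
Why: hydroboration–oxidation of the trisubstituted styrenyl alkene puts boron on C3 and hydrogen on C4 in a syn addition from the face opposite the C2 aryl group, so oxidation with retention should give the 2,3-trans-3,4-trans alcohol (C3 and C4 set by substrate control from C2).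

Step 6
Reactants: 11 (2R,3S,4S)-4-(2-bromoaryl)flavan-3-ol
Product: 12 (2R,3S,4S)-3,7-bis(benzyloxy)-2-[4-(benzyloxy)phenyl]-4-[4,5-bis(benzyloxy)-2-bromophenyl]chromane
Conditions: NaH, BnBr, Bu4NI (cat.), DMF, 0 °C → rt
Reagents that add atoms: benzyl bromide, BrCc1ccccc1
Why: Williamson benzylation of the secondary alcohol through its sodium alkoxide.

Step 7
Reactants: 13 L-tyrosine
Product: 14 (S)-2-hydroxy-3-(4-hydroxyphenyl)propanoic acid
Conditions: NaNO2, 1 M H2SO4, H2O, 0 °C → rt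
Reagents that add atoms: water, O
Why: diazotisation of the α-amino acid with carboxylate participation (α-lactone, double inversion) replaces NH2 by OH with net retention, so Cα of L-tyrosine becomes the future lower C3 (S).

Step 8
Reactants: 14 (S)-2-hydroxy-3-(4-hydroxyphenyl)propanoic acid
Product: 15 methyl (S)-2-hydroxy-3-(4-hydroxyphenyl)propanoate
Conditions: MeOH, H2SO4 (cat.), reflux
Reagents that add atoms: methanol, CO
Why: Fischer esterification, to which the phenol and the secondary alcohol are inert.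

Step 9
Reactants: 15 methyl (S)-2-hydroxy-3-(4-hydroxyphenyl)propanoate
Product: 16 methyl (S)-2-hydroxy-3-{4-[(triisopropylsilyl)oxy]phenyl}propanoate
Conditions: i-Pr3SiCl (1.05 equiv), imidazole, DMF, 0 °C → rt
Reagents that add atoms: chlorotriisopropylsilane, CC(C)[Si](Cl)(C(C)C)C(C)C
Why: chemoselective O-silylation, the bulky silyl chloride reacting with the phenol far faster than with the hindered α-hydroxy ester OH.

Step 10
Reactants: 16 methyl (S)-2-hydroxy-3-{4-[(triisopropylsilyl)oxy]phenyl}propanoate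
Product: 17 methyl (S)-2-(benzyloxy)-3-{4-[(triisopropylsilyl)oxy]phenyl}propanoate
Conditions: BnOC(=NH)CCl3, TfOH (5 mol%), CH2Cl2–cyclohexane, 0 °C → rt
Reagents that add atoms: benzyl 2,2,2-trichloroacetimidate, ClC(Cl)(Cl)C(=N)OCc1ccccc1
Why: acid-catalysed benzylation with the trichloroacetimidate avoids base and therefore epimerisation of the α-alkoxy ester.

Step 11
Reactants: 17 methyl (S)-2-(benzyloxy)-3-{4-[(triisopropylsilyl)oxy]phenyl}propanoate
Product: 18 (S)-2-(benzyloxy)-N-methoxy-N-methyl-3-{4-[(triisopropylsilyl)oxy]phenyl}propanamide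
Conditions: MeNH(OMe)·HCl, i-PrMgCl, THF, −20 → 0 °C
Reagents that add atoms: N,O-dimethylhydroxylamine hydrochloride, CNOC.Cl
Why: direct ester-to-Weinreb-amide conversion with the chloromagnesium amide at low temperature, conditions under which α-alkoxy esters keep their configuration.

Step 12
Reactants: 12 (2R,3S,4S)-3,7-bis(benzyloxy)-2-[4-(benzyloxy)phenyl]-4-[4,5-bis(benzyloxy)-2-bromophenyl]chromane; 18 (S)-2-(benzyloxy)-N-methoxy-N-methyl-3-{4-[(triisopropylsilyl)oxy]phenyl}propanamide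
Product: 20 (S)-2-(benzyloxy)-1-{4,5-bis(benzyloxy)-2-[(2R,3S,4R)-3,7-bis(benzyloxy)-2-(4-(benzyloxy)phenyl)chroman-4-yl]phenyl}-3-{4-[(triisopropylsilyl)oxy]phenyl}propan-1-one, via aryllithium 19 (not isolated)
Conditions: 12, t-BuLi (2 equiv), THF, −78 °C; then 18, −78 → −40 °C; aq NH4Cl
Reagents that add atoms: none
Why: Br/Li exchange is faster than any deprotonation at −78 °C and the aryllithium adds once to the Weinreb amide, whose chelated tetrahedral intermediate prevents over-addition and epimerisation (Weinreb ketone synthesis).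

Step 13
Reactants: 20 aryl α-benzyloxy ketone
Product: 21 (1R,2S)-2-(benzyloxy)-1-{4,5-bis(benzyloxy)-2-[(2R,3S,4R)-3,7-bis(benzyloxy)-2-(4-(benzyloxy)phenyl)chroman-4-yl]phenyl}-3-{4-[(triisopropylsilyl)oxy]phenyl}propan-1-ol
Conditions: Zn(BH4)2, Et2O–CH2Cl2, −20 → 0 °C
Reagents that add atoms: none
Why: chelation-controlled reduction, in which zinc ties the ketone and the α-benzyloxy oxygen into a Cram chelate and hydride enters opposite the CH2Ar group, should give the anti (1R,2S) alcohol that corresponds to the 2,3-trans arrangement of ring F.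

Step 14
Reactants: 21 anti alcohol with silylated phenol
Product: 22 (1R,2S)-2-(benzyloxy)-1-{4,5-bis(benzyloxy)-2-[(2R,3S,4R)-3,7-bis(benzyloxy)-2-(4-(benzyloxy)phenyl)chroman-4-yl]phenyl}-3-(4-hydroxyphenyl)propan-1-ol
Conditions: Bu4NF, THF, 0 °C
Reagents that add atoms: none
Why: fluoride cleaves the aryl silyl ether selectively and unmasks the only free phenol of the molecule for the key step.

Step 15
Reactants: 22 open-chain phenol with free C2 hydroxyl
Product: 26 (2R,3S)-3-(benzyloxy)-2-{4,5-bis(benzyloxy)-2-[(2R,3S,4R)-3,7-bis(benzyloxy)-2-(4-(benzyloxy)phenyl)chroman-4-yl]phenyl}chroman-7-ol, via hydroperoxydienone 23 (not isolated), via para-quinol 24 (not isolated), via oxa-Michael adduct 25 (not isolated)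
Conditions: Oxone (2KHSO5·KHSO4·K2SO4), NaHCO3, MeCN–THF–H2O, rt; Me2S; extractive solvent switch, then TsOH·H2O (30 mol%), CH2Cl2, rt → 40 °C
Reagents that add atoms: none
Why: Proposed new method: singlet oxygen released from Oxone/NaHCO3 should add to the only free phenol (ring D) to give hydroperoxydienone 23, Me2S reduces it to para-quinol 24, and acid then promotes conjugate addition of the C2 hydroxyl to the dienone β-carbon C8a (25) followed by loss of the C4a hydroxyl as water with enolisation, so that the C8a–H of 22 becomes the C8a–O1 bond of ring F. The closest known reactions are the Oxone-mediated dearomatisation of para-alkylphenols to para-quinols, the intramolecular oxa-Michael addition of hydroxyalkyl para-quinols, and the acid-induced dehydrative rearomatisation of quinol Michael adducts to meta-substituted phenols; their telescoped use to forge a chroman aryl–oxygen bond is untested. Ring F closes in the 6-exo-trig mode onto the enone. No permanent stereocentre is formed (the transient C4a and C8a centres of 25 vanish on aromatisation), and C2 and C3 keep their configurations because no bond to either carbon is broken. The step needs chemoselectivity for ring D, secured by its being the only free phenol, and selectivity for six- over five-membered closure, secured by the benzyl ether on O3; attack at either enone β-carbon converges on the same chroman after rearomatisation.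

Step 16
Reactants: 26 hexabenzyl ether with free 7-OH on ring D
Product: 27 (2R,3S,4R)-4-{2-[(2R,3S)-3,7-dihydroxychroman-2-yl]-4,5-dihydroxyphenyl}-2-(4-hydroxyphenyl)chromane-3,7-diol
Conditions: H2 (1 atm), Pd(OH)2/C, THF–MeOH, rt
Reagents that add atoms: none
Why: catalytic hydrogenolysis of the six O-benzyl ethers under neutral conditions should leave the benzylic ring ethers and all five stereocentres untouched, as is usual for flavan-3-ol oligomers.

**Compound list**

1 | 7-hydroxy-4H-chromen-4-one | O=c1ccoc2cc(O)ccc12 | starting material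
2 | 7-(benzyloxy)-4H-chromen-4-one | O=c1ccoc2cc(OCc3ccccc3)ccc12 | intermediate
3 | [4-(benzyloxy)phenyl]boronic acid | OB(O)c1ccc(OCc2ccccc2)cc1 | starting material
4 | (2S)-7-(benzyloxy)-2-[4-(benzyloxy)phenyl]chroman-4-one | c1ccccc1COc1ccc([C@H]2Oc3cc(OCc4ccccc4)ccc3C(=O)C2)cc1 | intermediate
5 | 4,5-dibromobenzene-1,2-diol | Oc1cc(Br)c(Br)cc1O | starting material
6 | 1,2-bis(benzyloxy)-4,5-dibromobenzene | Brc1cc(OCc2ccccc2)c(OCc2ccccc2)cc1Br | intermediate
7 | [4,5-bis(benzyloxy)-2-bromophenyl]magnesium chloride, LiCl complex (not isolated) | Cl[Mg]c1cc(OCc2ccccc2)c(OCc2ccccc2)cc1Br | intermediate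
8 | (2S)-7-(benzyloxy)-2-[4-(benzyloxy)phenyl]-4-[4,5-bis(benzyloxy)-2-bromophenyl]chroman-4-ol, C4 epimers (not isolated) | c1ccccc1COc1ccc([C@H]2Oc3cc(OCc4ccccc4)ccc3C(O)(c3cc(OCc4ccccc4)c(OCc4ccccc4)cc3Br)C2)cc1 | intermediate
9 | (2S)-7-(benzyloxy)-2-[4-(benzyloxy)phenyl]-4-[4,5-bis(benzyloxy)-2-bromophenyl]-2H-chromene | c1ccccc1COc1ccc([C@H]2Oc3cc(OCc4ccccc4)ccc3C(c3cc(OCc4ccccc4)c(OCc4ccccc4)cc3Br)=C2)cc1 | intermediate
10 | flavan-3-ylborane from 9, boron on C3 anti to both aryl groups, drawn as RBH2 (not isolated) | c1ccccc1COc1ccc([C@H]2Oc3cc(OCc4ccccc4)ccc3[C@@H](c3cc(OCc4ccccc4)c(OCc4ccccc4)cc3Br)[C@@H]2B)cc1 | intermediate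
11 | (2R,3S,4S)-7-(benzyloxy)-2-[4-(benzyloxy)phenyl]-4-[4,5-bis(benzyloxy)-2-bromophenyl]chroman-3-ol (2,3-trans-3,4-trans) | c1ccccc1COc1ccc([C@H]2Oc3cc(OCc4ccccc4)ccc3[C@@H](c3cc(OCc4ccccc4)c(OCc4ccccc4)cc3Br)[C@@H]2O)cc1 | intermediate
12 | (2R,3S,4S)-3,7-bis(benzyloxy)-2-[4-(benzyloxy)phenyl]-4-[4,5-bis(benzyloxy)-2-bromophenyl]chromane | c1ccccc1COc1ccc([C@H]2Oc3cc(OCc4ccccc4)ccc3[C@@H](c3cc(OCc4ccccc4)c(OCc4ccccc4)cc3Br)[C@@H]2OCc2ccccc2)cc1 | intermediate
13 | L-tyrosine | N[C@@H](Cc1ccc(O)cc1)C(=O)O | starting material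
14 | (S)-2-hydroxy-3-(4-hydroxyphenyl)propanoic acid | O[C@@H](Cc1ccc(O)cc1)C(=O)O | intermediate
15 | methyl (S)-2-hydroxy-3-(4-hydroxyphenyl)propanoate | COC(=O)[C@@H](O)Cc1ccc(O)cc1 | intermediate
16 | methyl (S)-2-hydroxy-3-{4-[(triisopropylsilyl)oxy]phenyl}propanoate | COC(=O)[C@@H](O)Cc1ccc(O[Si](C(C)C)(C(C)C)C(C)C)cc1 | intermediate
17 | methyl (S)-2-(benzyloxy)-3-{4-[(triisopropylsilyl)oxy]phenyl}propanoate | COC(=O)[C@@H](OCc1ccccc1)Cc1ccc(O[Si](C(C)C)(C(C)C)C(C)C)cc1 | intermediate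
18 | (S)-2-(benzyloxy)-N-methoxy-N-methyl-3-{4-[(triisopropylsilyl)oxy]phenyl}propanamide | CON(C)C(=O)[C@@H](OCc1ccccc1)Cc1ccc(O[Si](C(C)C)(C(C)C)C(C)C)cc1 | intermediate
19 | aryllithium from 12, Li in place of Br (not isolated) | c1ccccc1COc1ccc([C@H]2Oc3cc(OCc4ccccc4)ccc3[C@@H](c3cc(OCc4ccccc4)c(OCc4ccccc4)cc3[Li])[C@@H]2OCc2ccccc2)cc1 | intermediate
20 | (S)-2-(benzyloxy)-1-{4,5-bis(benzyloxy)-2-[(2R,3S,4R)-3,7-bis(benzyloxy)-2-(4-(benzyloxy)phenyl)chroman-4-yl]phenyl}-3-{4-[(triisopropylsilyl)oxy]phenyl}propan-1-one | c1ccccc1COc1ccc([C@H]2Oc3cc(OCc4ccccc4)ccc3[C@@H](c3cc(OCc4ccccc4)c(OCc4ccccc4)cc3C(=O)[C@@H](OCc3ccccc3)Cc3ccc(O[Si](C(C)C)(C(C)C)C(C)C)cc3)[C@@H]2OCc2ccccc2)cc1 | intermediate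
21 | (1R,2S)-2-(benzyloxy)-1-{4,5-bis(benzyloxy)-2-[(2R,3S,4R)-3,7-bis(benzyloxy)-2-(4-(benzyloxy)phenyl)chroman-4-yl]phenyl}-3-{4-[(triisopropylsilyl)oxy]phenyl}propan-1-ol | c1ccccc1COc1ccc([C@H]2Oc3cc(OCc4ccccc4)ccc3[C@@H](c3cc(OCc4ccccc4)c(OCc4ccccc4)cc3[C@@H](O)[C@@H](OCc3ccccc3)Cc3ccc(O[Si](C(C)C)(C(C)C)C(C)C)cc3)[C@@H]2OCc2ccccc2)cc1 | intermediate
22 | (1R,2S)-2-(benzyloxy)-1-{4,5-bis(benzyloxy)-2-[(2R,3S,4R)-3,7-bis(benzyloxy)-2-(4-(benzyloxy)phenyl)chroman-4-yl]phenyl}-3-(4-hydroxyphenyl)propan-1-ol | c1ccccc1COc1ccc([C@H]2Oc3cc(OCc4ccccc4)ccc3[C@@H](c3cc(OCc4ccccc4)c(OCc4ccccc4)cc3[C@@H](O)[C@@H](OCc3ccccc3)Cc3ccc(O)cc3)[C@@H]2OCc2ccccc2)cc1 | intermediate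
23 | 4-hydroperoxy-4-[(2S,3R)-2-(benzyloxy)-3-hydroxy-3-aryl-propyl]cyclohexa-2,5-dien-1-one, aryl as in 22 (not isolated) | c1ccccc1COc1ccc([C@H]2Oc3cc(OCc4ccccc4)ccc3[C@@H](c3cc(OCc4ccccc4)c(OCc4ccccc4)cc3[C@@H](O)[C@@H](OCc3ccccc3)CC3(OO)C=CC(=O)C=C3)[C@@H]2OCc2ccccc2)cc1 | intermediate
24 | 4-hydroxy-4-[(2S,3R)-2-(benzyloxy)-3-hydroxy-3-aryl-propyl]cyclohexa-2,5-dien-1-one, aryl as in 22 (not isolated) | c1ccccc1COc1ccc([C@H]2Oc3cc(OCc4ccccc4)ccc3[C@@H](c3cc(OCc4ccccc4)c(OCc4ccccc4)cc3[C@@H](O)[C@@H](OCc3ccccc3)CC3(O)C=CC(=O)C=C3)[C@@H]2OCc2ccccc2)cc1 | intermediate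
25 | (2R,3S)-3-(benzyloxy)-2-aryl-4a-hydroxy-3,4,4a,8a-tetrahydro-2H-chromen-7(8H)-one, aryl as in 22, ring-fusion epimers (not isolated) | c1ccccc1COc1ccc([C@H]2Oc3cc(OCc4ccccc4)ccc3[C@@H](c3cc(OCc4ccccc4)c(OCc4ccccc4)cc3[C@H]3OC4CC(=O)C=CC4(O)C[C@@H]3OCc3ccccc3)[C@@H]2OCc2ccccc2)cc1 | intermediate
26 | (2R,3S)-3-(benzyloxy)-2-{4,5-bis(benzyloxy)-2-[(2R,3S,4R)-3,7-bis(benzyloxy)-2-(4-(benzyloxy)phenyl)chroman-4-yl]phenyl}chroman-7-ol | c1ccccc1COc1ccc([C@H]2Oc3cc(OCc4ccccc4)ccc3[C@@H](c3cc(OCc4ccccc4)c(OCc4ccccc4)cc3[C@H]3Oc4cc(O)ccc4C[C@@H]3OCc3ccccc3)[C@@H]2OCc2ccccc2)cc1 | intermediate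
27 | (2R,3S,4R)-4-{2-[(2R,3S)-3,7-dihydroxychroman-2-yl]-4,5-dihydroxyphenyl}-2-(4-hydroxyphenyl)chromane-3,7-diol | Oc1ccc([C@H]2Oc3cc(O)ccc3[C@@H](c3cc(O)c(O)cc3[C@H]3Oc4cc(O)ccc4C[C@@H]3O)[C@@H]2O)cc1 | target

**Step count and risks**

Total step count: 16. Longest linear sequence: 10 steps (1 → 2 → 4 → 9 → 11 → 12 → 20 → 21 → 22 → 26 → 27; the branch from L-tyrosine is equally long).

Steps most likely to fail:

1. Step 15 (proposed new method). The dienone may not be captured by the hindered C2 hydroxyl, or the para-quinol may lose water toward the exocyclic quinone methide or undergo dienone–phenol rearrangement before it cyclises, so that rearomatisation delivers no aryl ether. Fallback with known chemistry (copper-catalysed intramolecular Ullmann etherification): it sets out from bromide 12, used as its aryllithium 19, and replaces the tyrosine fragment by a ring D precursor that already carries an ortho bromine. (R)-4-Benzyl-3-(benzyloxyacetyl)oxazolidin-2-one is alkylated (NaN(SiMe3)2, THF, −78 °C) with 4-(benzyloxy)-2-bromobenzyl bromide to give the alkylated glycolate imide F1. MeNH(OMe)·HCl/AlMe3 converts it into the bromo Weinreb amide F2. Aryllithium 19 is transmetalated with MgBr2·OEt2, to avoid halogen–metal scrambling with the aryl bromide of F2, and added to F2 to give the bromo ketone F3. Zn(BH4)2 reduction gives the anti bromo alcohol F4. CuI, 3,4,7,8-tetramethyl-1,10-phenanthroline and Cs2CO3 in toluene at 110 °C close ring F to the heptabenzyl ether F5. Hydrogenolysis as in step 16 brings the sequence back to the route at 27.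

2. Step 4. The hindered aryl Grignard reagent may enolise the flavanone instead of adding, and the enolate can open to the chalcone phenoxide, which erodes the C2 configuration and returns ketone. Fallback (the enantio-determining event is moved behind the C4–aryl bond formation): it sets out from 6 via 7. Commercial 4′,7-dihydroxyflavone is benzylated (BnBr, K2CO3) to 4′,7-bis(benzyloxy)flavone F6, which has no enolisable or stereogenic centre. Addition of 7 and work-up with HBF4·OEt2 gives the 4-arylflavylium tetrafluoroborate F7. Chiral phosphoric acid-catalysed 1,4-transfer hydrogenation with a Hantzsch ester (catalyst antipode chosen for the 4S product) gives the 4H-chromene F8. Hydroboration–oxidation (BH3·THF, then NaOH/H2O2; boron on C3 anti to the 4-aryl group, hydrogen on C2 syn to it) brings the sequence back to the route at 11.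

3. Step 12. The ortho-flanked aryllithium may be quenched by proton transfer or add too slowly to the amide, leaving the debrominated flavan. Fallback (a more electrophilic partner, with the oxidation level restored afterwards): it sets out from ester 17 and bromide 12. Reduction of 17 with i-Bu2AlH (CH2Cl2, −78 °C) gives the α-benzyloxy aldehyde F9. Addition of aryllithium 19 gives the carbinol epimers F10. Oxidation with Dess–Martin periodinane brings the sequence back to the route at 20.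

**Further compounds**

F1 | step 15 | (R)-4-benzyl-3-[(S)-2-(benzyloxy)-3-(4-(benzyloxy)-2-bromophenyl)propanoyl]oxazolidin-2-one | O=C1N(C(=O)[C@@H](OCc2ccccc2)Cc2ccc(OCc3ccccc3)cc2Br)[C@H](Cc2ccccc2)CO1
F2 | step 15 | (S)-2-(benzyloxy)-3-[4-(benzyloxy)-2-bromophenyl]-N-methoxy-N-methylpropanamide | CON(C)C(=O)[C@@H](OCc1ccccc1)Cc1ccc(OCc2ccccc2)cc1Br
F3 | step 15 | (S)-2-(benzyloxy)-1-{4,5-bis(benzyloxy)-2-[(2R,3S,4R)-3,7-bis(benzyloxy)-2-(4-(benzyloxy)phenyl)chroman-4-yl]phenyl}-3-[4-(benzyloxy)-2-bromophenyl]propan-1-one | c1ccccc1COc1ccc([C@H]2Oc3cc(OCc4ccccc4)ccc3[C@@H](c3cc(OCc4ccccc4)c(OCc4ccccc4)cc3C(=O)[C@@H](OCc3ccccc3)Cc3ccc(OCc4ccccc4)cc3Br)[C@@H]2OCc2ccccc2)cc1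
F4 | step 15 | (1R,2S)-2-(benzyloxy)-1-{4,5-bis(benzyloxy)-2-[(2R,3S,4R)-3,7-bis(benzyloxy)-2-(4-(benzyloxy)phenyl)chroman-4-yl]phenyl}-3-[4-(benzyloxy)-2-bromophenyl]propan-1-ol | c1ccccc1COc1ccc([C@H]2Oc3cc(OCc4ccccc4)ccc3[C@@H](c3cc(OCc4ccccc4)c(OCc4ccccc4)cc3[C@@H](O)[C@@H](OCc3ccccc3)Cc3ccc(OCc4ccccc4)cc3Br)[C@@H]2OCc2ccccc2)cc1
F5 | step 15 | (2R,3S,4R)-3,7-bis(benzyloxy)-2-[4-(benzyloxy)phenyl]-4-{4,5-bis(benzyloxy)-2-[(2R,3S)-3,7-bis(benzyloxy)chroman-2-yl]phenyl}chromane | c1ccccc1COc1ccc([C@H]2Oc3cc(OCc4ccccc4)ccc3[C@@H](c3cc(OCc4ccccc4)c(OCc4ccccc4)cc3[C@H]3Oc4cc(OCc5ccccc5)ccc4C[C@@H]3OCc3ccccc3)[C@@H]2OCc2ccccc2)cc1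
F6 | step 4 | 7-(benzyloxy)-2-[4-(benzyloxy)phenyl]-4H-chromen-4-one | O=c1cc(-c2ccc(OCc3ccccc3)cc2)oc2cc(OCc3ccccc3)ccc12
F7 | step 4 | 7-(benzyloxy)-2-[4-(benzyloxy)phenyl]-4-[4,5-bis(benzyloxy)-2-bromophenyl]chromenylium tetrafluoroborate | c1ccccc1COc1ccc(-c2cc(-c3cc(OCc4ccccc4)c(OCc4ccccc4)cc3Br)c3ccc(OCc4ccccc4)cc3[o+]2)cc1.F[B-](F)(F)F
F8 | step 4 | (4S)-7-(benzyloxy)-2-[4-(benzyloxy)phenyl]-4-[4,5-bis(benzyloxy)-2-bromophenyl]-4H-chromene | c1ccccc1COc1ccc(C2Oc3cc(OCc4ccccc4)ccc3[C@@H](c3cc(OCc4ccccc4)c(OCc4ccccc4)cc3Br)C=2)cc1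
F9 | step 12 | (S)-2-(benzyloxy)-3-{4-[(triisopropylsilyl)oxy]phenyl}propanal | O=C[C@@H](OCc1ccccc1)Cc1ccc(O[Si](C(C)C)(C(C)C)C(C)C)cc1
F10 | step 12 | (2S)-2-(benzyloxy)-1-{4,5-bis(benzyloxy)-2-[(2R,3S,4R)-3,7-bis(benzyloxy)-2-(4-(benzyloxy)phenyl)chroman-4-yl]phenyl}-3-{4-[(triisopropylsilyl)oxy]phenyl}propan-1-ol, C1 epimers | c1ccccc1COc1ccc([C@H]2Oc3cc(OCc4ccccc4)ccc3[C@@H](c3cc(OCc4ccccc4)c(OCc4ccccc4)cc3C(O)[C@@H](OCc3ccccc3)Cc3ccc(O[Si](C(C)C)(C(C)C)C(C)C)cc3)[C@@H]2OCc2ccccc2)cc1
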